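## Retrosynthetic overview (disconnections listed in the forward sense; read upwards for the retrosynthesis)

1. C–C fragment union: acid chloride 1 + benzylzinc 2 → aryl ketone 3, which already holds all 25 carbons of the target.
2. The carbocycle is never built: the anisole ring of 3 is reduced (dienol ether 4), hydrolysed to cyclohexenone 5 and oxidised to ene-dione 6.
3. Key disconnection, the tertiary C–O bond: ketoxime 7 closes through oxygen onto the enone β-carbon (5-exo, catalyst-controlled) to spiro-isoxazoline 8. This is the only ring formed in the route and the step that sets the stereocentre.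
4. Ring C=C: dehydrogenation of 8 (enolate 9, sulfilimine 10) on the side away from the spiro carbon gives enone 11.
5. N–O cleavage (ketimine 12) opens the temporary isoxazoline again to the β-hydroxy ketone 13 (target).

Assumption: the facial sense of the new step 4 must be settled by experiment; the quinine-derived catalyst is written, and its quinidine-derived pseudo-enantiomer is used if the quinine series gives (5S); oleoyl chloride is taken as the pure (9Z) grade.

## Route

Step 1
Reactants: 1 (9Z)-octadec-9-enoyl chloride (oleoyl chloride); 2 (3-methoxybenzyl)zinc chloride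
Product: 3 (10Z)-1-(3-methoxyphenyl)nonadec-10-en-2-one
Conditions: Pd(PPh3)4 (2 mol %), THF, 0 °C → rt
Reagents that add atoms: none
Why: Negishi acylation (acid chloride adds to zerovalent palladium, the benzyl group is transferred from zinc, reductive elimination) stops at the ketone and does not touch the Z-alkene; no stereocentre is formed.

Step 2
Reactants: 3 (10Z)-1-(3-methoxyphenyl)nonadec-10-en-2-one
Product: 5 rac-3-[(10Z)-2-hydroxynonadec-10-en-1-yl]cyclohex-2-en-1-one, via Birch dienol ether 4 (not isolated)
Conditions: Li, NH3(l), t-BuOH, THF, −78 → −33 °C; then 1 M HCl, THF, rt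
Reagents that add atoms: water, O
Why: Birch reduction of the m-alkylanisole gives the 2,5-dihydroanisole 4 (the ketone goes to the alkoxide in the same pot, the isolated Z-alkene is inert to Li/NH3), and acid hydrolysis of the enol ether with migration of the double bond into conjugation gives the 3-substituted cyclohex-2-enone; the carbinol carbon is formed racemic and is removed again in step 3.

Step 3
Reactants: 5 rac-3-[(10Z)-2-hydroxynonadec-10-en-1-yl]cyclohex-2-en-1-one
Product: 6 3-[(10Z)-2-oxononadec-10-en-1-yl]cyclohex-2-en-1-one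
Conditions: Dess–Martin periodinane, CH2Cl2, 0 °C → rt
Reagents that add atoms: none
Why: Dess–Martin oxidation of the secondary alcohol is near-neutral and leaves the enone, the Z-alkene and the doubly activated CH2 alone; 6 is used at once.

Step 4
Reactants: 6 3-[(10Z)-2-oxononadec-10-en-1-yl]cyclohex-2-en-1-one
Product: 8 (5R)-3-[(8Z)-heptadec-8-en-1-yl]-1-oxa-2-azaspiro[4.5]dec-2-en-7-one, via ketoxime 7 (not isolated)
Conditions: NH2OH·HCl (1.0 equiv), NaOAc, MeOH, 0 °C; extractive work-up, crude oxime taken on; then 9-amino-9-deoxy-epi-quinine [(8α,9S)-6′-methoxycinchonan-9-amine] (20 mol %), CF3CO2H (40 mol %), toluene, 0 °C → rt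
Reagents that add atoms: hydroxylamine hydrochloride, Cl.NO
Why: Proposed new method: catalytic enantioselective intramolecular oxime oxa-Michael (5-exo-trig) spirocyclisation onto a β,β-disubstituted cyclic enone. One equivalent of hydroxylamine condenses with the saturated, more electrophilic side-chain ketone to give ketoxime 7; the primary amine of the cinchona catalyst converts the hindered ring enone into a chiral iminium ion, the quinuclidine nitrogen hydrogen-bonds the oxime O–H and delivers the oxygen to one face of C3, and hydrolysis of the resulting enamine releases 8 with the tetrasubstituted (5R) C–O stereocentre; the closure is downhill because the oxime O–H bond is weak, only oxygen can reach C3 through a five-membered transition state, and the acid co-catalyst interconverts the oxime E/Z isomers so that both drain through the cyclisable one. Closest known reaction types: primary-amine (iminium) catalysed intermolecular oxa-Michael addition of oximes to acyclic enones, epoxidation of 3-substituted cyclohexenones by the same catalysts (which also creates a tetrasubstituted C–O carbon), and the phase-transfer hydroxylamine/enone cascade to 5,5-disubstituted 2-isoxazolines.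

Step 5
Reactants: 8 (5R)-3-[(8Z)-heptadec-8-en-1-yl]-1-oxa-2-azaspiro[4.5]dec-2-en-7-one
Product: 11 (5R)-3-[(8Z)-heptadec-8-en-1-yl]-1-oxa-2-azaspiro[4.5]deca-2,8-dien-7-one, via lithium enolate 9 (not isolated), via α-sulfilimino ketone 10 (not isolated)
Conditions: LiN(i-Pr)2 (1.05 equiv), THF, −78 °C; then PhS(Cl)=N-t-Bu, −78 °C; pH 7 buffer quench
Reagents that add atoms: none
Why: Mukaiyama dehydrogenation: the amide base removes the less hindered α′-proton away from the spiro carbon (kinetic control, which also avoids the enolate that could expel the β-oxygen), enolate 9 attacks sulfur and sulfilimine 10 undergoes syn-elimination to the enone; the isoxazoline masks the side-chain ketone and the tertiary alcohol so only one ketone can react, and the stereocentre carries no hydrogen and is untouched.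

Step 6
Reactants: 11 (5R)-3-[(8Z)-heptadec-8-en-1-yl]-1-oxa-2-azaspiro[4.5]deca-2,8-dien-7-one
Product: 13 (5R)-5-hydroxy-5-[(10Z)-2-oxononadec-10-en-1-yl]cyclohex-2-en-1-one, via β-hydroxy ketimine 12 (not isolated)
Conditions: Mo(CO)6 (1 equiv), MeCN–H2O (10:1), 70 °C
Reagents that add atoms: water, O
Why: Reductive N–O cleavage of a 2-isoxazoline by zerovalent molybdenum, followed by hydrolysis of the N–H ketimine 12 by water, unmasks the β-hydroxy ketone under near-neutral conditions that spare the enone and the Z-alkene; the C–O bond at the stereocentre is not broken, so (5R) is retained.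

## Compound list

1 | (9Z)-octadec-9-enoyl chloride (oleoyl chloride) | CCCCCCCC/C=C\CCCCCCCC(=O)Cl | starting material
2 | (3-methoxybenzyl)zinc chloride (commercial THF solution) | COc1cccc(C[Zn]Cl)c1 | starting material
3 | (10Z)-1-(3-methoxyphenyl)nonadec-10-en-2-one | CCCCCCCC/C=C\CCCCCCCC(=O)Cc1cccc(OC)c1 | intermediate
4 | (10Z)-1-(5-methoxycyclohexa-1,4-dien-1-yl)nonadec-10-en-2-ol (racemic) | CCCCCCCC/C=C\CCCCCCCC(O)CC1=CCC=C(OC)C1 | intermediate (not isolated)
5 | rac-3-[(10Z)-2-hydroxynonadec-10-en-1-yl]cyclohex-2-en-1-one | CCCCCCCC/C=C\CCCCCCCC(O)CC1=CC(=O)CCC1 | intermediate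
6 | 3-[(10Z)-2-oxononadec-10-en-1-yl]cyclohex-2-en-1-one | CCCCCCCC/C=C\CCCCCCCC(=O)CC1=CC(=O)CCC1 | intermediate
7 | 3-[(10Z)-2-(hydroxyimino)nonadec-10-en-1-yl]cyclohex-2-en-1-one (oxime E/Z mixture) | CCCCCCCC/C=C\CCCCCCCC(=NO)CC1=CC(=O)CCC1 | intermediate (not isolated)
8 | (5R)-3-[(8Z)-heptadec-8-en-1-yl]-1-oxa-2-azaspiro[4.5]dec-2-en-7-one | CCCCCCCC/C=C\CCCCCCCC1=NO[C@@]2(C1)CCCC(=O)C2 | intermediate
9 | lithium (5R)-3-[(8Z)-heptadec-8-en-1-yl]-1-oxa-2-azaspiro[4.5]deca-2,7-dien-7-olate | CCCCCCCC/C=C\CCCCCCCC1=NO[C@@]2(C1)CCC=C([O-])C2.[Li+] | intermediate (not isolated)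
10 | (5R)-8-(N-tert-butyl-S-phenylsulfinimidoyl)-3-[(8Z)-heptadec-8-en-1-yl]-1-oxa-2-azaspiro[4.5]dec-2-en-7-one (epimers at C8 and S) | CCCCCCCC/C=C\CCCCCCCC1=NO[C@@]2(C1)CCC(S(=NC(C)(C)C)c1ccccc1)C(=O)C2 | intermediate (not isolated)
11 | (5R)-3-[(8Z)-heptadec-8-en-1-yl]-1-oxa-2-azaspiro[4.5]deca-2,8-dien-7-one | CCCCCCCC/C=C\CCCCCCCC1=NO[C@@]2(C1)CC=CC(=O)C2 | intermediate
12 | (5R)-5-hydroxy-5-[(10Z)-2-iminononadec-10-en-1-yl]cyclohex-2-en-1-one | CCCCCCCC/C=C\CCCCCCCC(=N)C[C@]1(O)CC=CC(=O)C1 | intermediate (not isolated)
13 | (5R)-5-hydroxy-5-[(10Z)-2-oxononadec-10-en-1-yl]cyclohex-2-en-1-one | CCCCCCCC/C=C\CCCCCCCC(=O)C[C@]1(O)CC=CC(=O)C1 | target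

## Step count and risks

Total step count: 6. Longest linear sequence: 6 steps (fully linear from 1 and 2).

The three steps most likely to fail:

**Step 4 (the new spirocyclisation).** The risks are racemic background closure of 7 during oximation, partial oximation of the ring ketone, and loss of ee through reversible ring opening. The fallback uses known chemistry, sets out from 6 and comes back at 8. Compound 6 is oximated as before (oxime 7) and closed without chiral control by ordinary base-mediated oxime oxa-Michael addition (catalytic Et3N, CH2Cl2, rt). This gives racemic 3-[(8Z)-heptadec-8-en-1-yl]-1-oxa-2-azaspiro[4.5]dec-2-en-7-one F1. Preparative chromatography on a chiral stationary phase (amylose tris(3,5-dimethylphenylcarbamate), CO2/MeOH) then separates 8 from (5S)-3-[(8Z)-heptadec-8-en-1-yl]-1-oxa-2-azaspiro[4.5]dec-2-en-7-one F2, which is discarded. The absolute configuration is assigned by comparing the rotation of the final product with the natural material.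

**Step 5 (dehydrogenation).** The risks are enolisation towards the spiro carbon, which would expel the oximate and lead to ring opening or aromatisation, and an incomplete sulfilimine elimination. The fallback sets out from 8 and comes back at 11. Compound 8 is silylated under in-situ-quench conditions (LiN(i-Pr)2 added to 8 and Me3SiCl in THF at −78 °C, so the enolate is trapped as it forms). This gives the silyl enol ether (5R)-3-[(8Z)-heptadec-8-en-1-yl]-7-[(trimethylsilyl)oxy]-1-oxa-2-azaspiro[4.5]deca-2,7-diene F3, which is isolated. F3 is oxidised with Pd(OAc)2 in MeCN at rt (Saegusa–Ito oxidation, through a divalent palladium enolate and β-hydride elimination) to give 11.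

**Step 6 (N–O cleavage).** The alkoxide or ketimine stage can undergo retro-aldol cleavage or dehydration, both driven by aromatisation of the cyclohexenone ring, and ammonia is released at 70 °C. The fallback sets out from 11 and comes back at 13, and takes the ring carbonyl out of play first.
- 11 is reduced 1,2 with NaBH4/CeCl3·7H2O (MeOH, −78 °C; Luche reduction) to the allylic alcohol (5R)-3-[(8Z)-heptadec-8-en-1-yl]-1-oxa-2-azaspiro[4.5]deca-2,8-dien-7-ol F4 (both C7 epimers).
- Mo(CO)6 in MeCN–H2O cleaves the N–O bond through the ketimine (10Z)-1-[(1R)-1,5-dihydroxycyclohex-3-en-1-yl]nonadec-10-en-2-imine F5 (not isolated). Hydrolysis gives the dihydroxy ketone (10Z)-1-[(1S)-1,5-dihydroxycyclohex-3-en-1-yl]nonadec-10-en-2-one F6, which has no aromatisation pathway.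
- MnO2 (CH2Cl2, rt) oxidises only the allylic secondary alcohol and gives 13.

## Further compounds

F1 | step 4 | racemic 3-[(8Z)-heptadec-8-en-1-yl]-1-oxa-2-azaspiro[4.5]dec-2-en-7-one | CCCCCCCC/C=C\CCCCCCCC1=NOC2(C1)CCCC(=O)C2
F2 | step 4 | (5S)-3-[(8Z)-heptadec-8-en-1-yl]-1-oxa-2-azaspiro[4.5]dec-2-en-7-one | CCCCCCCC/C=C\CCCCCCCC1=NO[C@]2(C1)CCCC(=O)C2
F3 | step 5 | (5R)-3-[(8Z)-heptadec-8-en-1-yl]-7-[(trimethylsilyl)oxy]-1-oxa-2-azaspiro[4.5]deca-2,7-diene | CCCCCCCC/C=C\CCCCCCCC1=NO[C@@]2(C1)CCC=C(O[Si](C)(C)C)C2
F4 | step 6 | (5R)-3-[(8Z)-heptadec-8-en-1-yl]-1-oxa-2-azaspiro[4.5]deca-2,8-dien-7-ol (both C7 epimers) | CCCCCCCC/C=C\CCCCCCCC1=NO[C@@]2(C1)CC=CC(O)C2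
F5 | step 6 | (10Z)-1-[(1R)-1,5-dihydroxycyclohex-3-en-1-yl]nonadec-10-en-2-imine (both C5 epimers) | CCCCCCCC/C=C\CCCCCCCC(=N)C[C@]1(O)CC=CC(O)C1
F6 | step 6 | (10Z)-1-[(1S)-1,5-dihydroxycyclohex-3-en-1-yl]nonadec-10-en-2-one (both C5 epimers) | CCCCCCCC/C=C\CCCCCCCC(=O)C[C@]1(O)CC=CC(O)C1
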